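**Slow chain.** What worried me in this chain was slowness: a run of 12 s might end with much of the charge still on its way to the target, and I had to decide how much starting material the next run was worth.

| setting | Thursday's | Wednesday's | Sunday's | Tuesday's |
|---|---|---|---|---|
| starting material | 0.080 M | 0.12 M | 0.20 M | 0.25 M |
| time | 12 s | 12 s | 12 s | 12 s |

1. [target] at the end for Thursday's, Wednesday's, Sunday's, Tuesday's, in this order
2. how that number moves from the first to the last of them (rises, then falls / falls all the way / falls, then rises / rises all the way / hardly changes)

- "hardly changes" means that all values lie within two and a half points (for a concentration: within two and a half percent of the largest)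
- run time (Thursday's): 12 s

    intermediate B → target (k1 = 0.22 s⁻¹)
    intermediate A ⇌ intermediate C (K2 = 0.80, k2 = 0.027 s⁻¹)
    intermediate A → intermediate B (k3 = 0.18 s⁻¹)
    target ⇌ isomer of the product (K4 = 3.9, k4 = 0.11 s⁻¹)
    starting material → intermediate A (k5 = 0.36 s⁻¹)
    intermediate B → decomposed reagent (k6 = 0.021 s⁻¹)

**Counting turnovers.** The step from starting material to intermediate A, at 0.36 s⁻¹, came to 4.32 turnovers, a turnover count being the rate constant of a step times the run time, and since each step has a single species on its left, that count holds no concentration. So I expected 1.33% of the starting material to remain in Thursday's flask and the same part of the larger charge in Tuesday's. The step from intermediate A to intermediate B reaches 2.16 turnovers, fewer than the first step, and the step from target to its isomer reaches 1.32, so I could not put a fraction on the target by hand.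

**My decision.** I committed to the proportion instead: [target] at the end should grow from Thursday's to Tuesday's by the ratio of the charges, 3.12, with the fraction of the charge unchanged. Since on that reckoning the fraction did not move with the charge, I decided to set the charge of the next run by the amount of target I needed, and to keep the same 12 s.

**The forecast.** The forecast gave 0.0246 M, 0.0369 M, 0.0614 M and 0.0768 M, so that the number rises all the way, on the ground that [target] is “the same fraction of the starting concentration in each run”. It went further than I did by naming that fraction, roughly 0.31.

**The simulation.** It gave 0.0246 M, 0.0370 M, 0.0616 M and 0.0770 M, so the number rises all the way.

**What stood.** In Thursday's flask, half of the turnover of the step from starting material to intermediate A up to the end was done by 1.89 s, earlier than the 3.9 s half-life of intermediate A by its step to intermediate B, and at 1.89 s intermediate A was made 2.22 times as fast as it was used, with 41.2% of the charge standing as intermediate A at 6.00 s against 13.5% as target. After its 4.32 turnovers, Thursday's flask held 1.3% of its starting material at the end, and Tuesday's flask, after the same 4.32 turnovers, held 1.33%.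

The numbers of this flask stand for no real mixture; what happens was integrated by code.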